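## Retrosynthetic overview

1. Target 14 ⇐ 13: the last C–C bond is C-prenylation of the enolised 2-acyl-1,3-dione carbon, from the face of the one-carbon ketone bridge.
2. 13 ⇐ 11 (key step): an oxidative radical 5-exo closure builds the bicyclo[3.2.1]octane; radical-to-cation crossover and a 2-butynyl (methylacetylene) terminator then close the cyclopentane and deliver the acetyl group directly.
3. 11 ⇐ 9: enantioselective dearomative C-prenylation creates the one stereocentre that controls all the others.
4. 9 ⇐ 1 + 2 + 5 + 7: polyketide-type assembly (two Claisen acylations, then a carboxylative Claisen cyclisation); the butynyl chain is carried in from 2.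
5. Ring order: aromatic six-membered ring, then cyclopentanone (radical), then cyclopentane (cationic).

Assumption: enolisable polycarbonyl compounds are drawn as one tautomer (open chains as keto forms, rings as the enol named); CIP descriptors refer to the tautomer drawn.

## Route

**Step 1**
Reactants: 1 3-methylbutan-2-one; 2 hex-4-ynoic acid
Product: 4 2-methyldec-8-yne-3,5-dione, via hex-4-ynoyl imidazolide 3 (not isolated)
Conditions: 2, 1,1'-carbonyldiimidazole, THF, 23 °C; then 1 (2.2 equiv), LiN(i-Pr)2 (2.2 equiv), THF, −78 → 0 °C; 1 M HCl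
Reagents that add atoms: none
Why: Crossed Claisen acylation, in which LiN(i-Pr)2 forms the kinetic enolate on the methyl side of 1 and the acyl imidazole acylates that carbon, the extra enolate absorbing the acidic proton of the 1,3-diketone; no stereocentre is formed.

**Step 2**
Reactants: 4 2-methyldec-8-yne-3,5-dione; 5 methyl propanoate
Product: 6 4-(but-2-yn-1-yl)-8-methylnonane-3,5,7-trione
Conditions: 4 (2.0 equiv), LiN(i-Pr)2 (4.0 equiv), THF, 0 °C; then 5 (1.0 equiv), 0 → 23 °C; 1 M HCl
Reagents that add atoms: none
Why: Hauser–Harris dianion acylation, in which the second deprotonation occurs at the CH2 next to the chain rather than at the isopropyl CH and this most nucleophilic carbanion is C-acylated by the ester (the second equivalent of dianion deprotonates the product); no stable stereocentre is formed.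

**Step 3**
Reactants: 6 4-(but-2-yn-1-yl)-8-methylnonane-3,5,7-trione; 7 dimethyl carbonate
Product: 9 1-[3-(but-2-yn-1-yl)-2,4,6-trihydroxy-5-methylphenyl]-2-methylpropan-1-one, via triketo ester 8 (not isolated)
Conditions: LiN(i-Pr)2 (3.3 equiv), THF, −78 → 0 °C; 7, 0 °C; then Mg(OMe)2, MeOH, 65 °C; 1 M HCl
Reagents that add atoms: none
Why: Harris-type biomimetic polyketide sequence, in which the trianion is methoxycarbonylated at its terminal ethyl carbanion and the 3,5,7-triketo ester undergoes magnesium-templated Claisen cyclisation (central carbanion onto the ester) and aromatises to the achiral acylphloroglucinol.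

**Step 4**
Reactants: 9 1-[3-(but-2-yn-1-yl)-2,4,6-trihydroxy-5-methylphenyl]-2-methylpropan-1-one; 10 1-bromo-3-methylbut-2-ene
Product: 11 (4S)-2-(but-2-yn-1-yl)-3,5-dihydroxy-4-methyl-4-(3-methylbut-2-en-1-yl)-6-(2-methylpropanoyl)cyclohexa-2,5-dien-1-one
Conditions: 10 (1.05 equiv), O-allyl-N-(9-anthracenylmethyl)cinchonidinium bromide (10 mol %), CsOH·H2O (3 equiv), toluene–CH2Cl2 (1:1), −50 °C
Reagents that add atoms: none
Why: Proposed new method: asymmetric phase-transfer alkylative dearomatisation, in which the chiral ammonium cation ion-pairs with the phenoxide and screens one face of the methyl-bearing ring carbon (less hindered than the butynyl-bearing one), so that the allylic bromide adds there by SN2 and creates the quaternary centre, required as (S); the closest known reaction is the cinchona phase-transfer alkylative dearomatisation of dialkylated acylphloroglucinols used for hyperibone K, extended here from a Michael-type electrophile to an allylic bromide.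

**Step 5 (key step)**
Reactants: 11 (4S)-2-(but-2-yn-1-yl)-3,5-dihydroxy-4-methyl-4-(3-methylbut-2-en-1-yl)-6-(2-methylpropanoyl)cyclohexa-2,5-dien-1-one
Product: 13 (1S,3R,5R,7S)-3-acetyl-10-hydroxy-4,4,7-trimethyl-9-(2-methylpropanoyl)tricyclo[5.3.1.0^{1,5}]undec-9-ene-8,11-dione, via isopropenyl bicyclic dione 12 (not isolated)
Conditions: Mn(OAc)3·2H2O (2.2 equiv), Cu(OAc)2·H2O (1.0 equiv), AcOH, 23 °C; then CF3CO2H–H2O (9:1), 0 → 23 °C
Reagents that add atoms: water O
Why: Proposed new method: trivalent manganese oxidises the enolised triketone to the radical at the butynyl-bearing carbon, which closes 5-exo onto the prenyl alkene on the only face the tether allows (fixing both bridgeheads from the (S) centre, the side chain turning exo to fix the ring-fusion CH), divalent copper oxidises the tertiary radical to the isopropenyl compound 12, and aqueous CF3CO2H re-forms the tertiary cation, which the 2-butynyl group captures in a Johnson-type cation–alkyne closure to a linear vinyl cation that is hydrated to an enol and protonated on the open face, anti to the bridging ketone and the axial methyl, giving the acetyl epimer required (3R); the closest known reactions are the manganese/copper oxidative cyclisations used for the ialibinones and Johnson's methylacetylene-terminated cyclisation to 17-acetyl steroids.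

**Step 6**
Reactants: 13 (1S,3R,5R,7S)-3-acetyl-10-hydroxy-4,4,7-trimethyl-9-(2-methylpropanoyl)tricyclo[5.3.1.0^{1,5}]undec-9-ene-8,11-dione; 10 1-bromo-3-methylbut-2-ene
Product: 14 (1R,3R,5R,7S,9S)-3-acetyl-4,4,7-trimethyl-9-(3-methylbut-2-en-1-yl)-9-(2-methylpropanoyl)tricyclo[5.3.1.0^{1,5}]undecane-8,10,11-trione
Conditions: 10 (1.3 equiv), K2CO3 (2 equiv), Pd(PPh3)4 (5 mol %), THF, 0 → 23 °C
Reagents that add atoms: none
Why: Tsuji–Trost-type C-alkylation, in which the triketone enolate attacks the less substituted terminus of the π-prenyl palladium complex at its only nucleophilic carbon (any O-prenyl ether re-ionises on zerovalent palladium and is funnelled to carbon), on the face syn to the one-carbon ketone bridge because the other face is screened by the endo hydrogens of the two-carbon bridge, which sets (9S).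

## Compound list

1 | 3-methylbutan-2-one | CC(=O)C(C)C | starting material
2 | hex-4-ynoic acid | CC#CCCC(=O)O | starting material
3 | 1-(1H-imidazol-1-yl)hex-4-yn-1-one | CC#CCCC(=O)n1ccnc1 | intermediate
4 | 2-methyldec-8-yne-3,5-dione | CC(C)C(=O)CC(=O)CCC#CC | intermediate
5 | methyl propanoate | CCC(=O)OC | starting material
6 | 4-(but-2-yn-1-yl)-8-methylnonane-3,5,7-trione | CCC(=O)C(CC#CC)C(=O)CC(=O)C(C)C | intermediate
7 | dimethyl carbonate | COC(=O)OC | starting material
8 | methyl 4-(but-2-yn-1-yl)-2,8-dimethyl-3,5,7-trioxononanoate | COC(=O)C(C)C(=O)C(CC#CC)C(=O)CC(=O)C(C)C | intermediate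
9 | 1-[3-(but-2-yn-1-yl)-2,4,6-trihydroxy-5-methylphenyl]-2-methylpropan-1-one | CC#CCc1c(O)c(C)c(O)c(C(=O)C(C)C)c1O | intermediate
10 | 1-bromo-3-methylbut-2-ene | CC(C)=CCBr | starting material
11 | (4S)-2-(but-2-yn-1-yl)-3,5-dihydroxy-4-methyl-4-(3-methylbut-2-en-1-yl)-6-(2-methylpropanoyl)cyclohexa-2,5-dien-1-one | CC#CCC1=C(O)[C@](C)(CC=C(C)C)C(O)=C(C(=O)C(C)C)C1=O | intermediate
12 | (1S,5S,6R)-5-(but-2-yn-1-yl)-4-hydroxy-1-methyl-3-(2-methylpropanoyl)-6-(prop-1-en-2-yl)bicyclo[3.2.1]oct-3-ene-2,8-dione | CC#CC[C@]12C(=O)[C@](C)(C[C@@H]1C(C)=C)C(=O)C(C(=O)C(C)C)=C2O | intermediate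
13 | (1S,3R,5R,7S)-3-acetyl-10-hydroxy-4,4,7-trimethyl-9-(2-methylpropanoyl)tricyclo[5.3.1.0^{1,5}]undec-9-ene-8,11-dione | CC(=O)[C@@H]1C[C@]23C(=O)[C@](C)(C[C@@H]2C1(C)C)C(=O)C(C(=O)C(C)C)=C3O | intermediate
14 | (1R,3R,5R,7S,9S)-3-acetyl-4,4,7-trimethyl-9-(3-methylbut-2-en-1-yl)-9-(2-methylpropanoyl)tricyclo[5.3.1.0^{1,5}]undecane-8,10,11-trione | CC(=O)[C@@H]1C[C@]23C(=O)[C@](C)(C[C@@H]2C1(C)C)C(=O)[C@](CC=C(C)C)(C(=O)C(C)C)C3=O | target

## Step count and risks

Total steps: 6. Longest linear sequence: 6 (1 + 2 → 4 → 6 → 9 → 11 → 13 → 14).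

The three steps most likely to fail:

**Step 4.** The site of alkylation (methyl-bearing versus butynyl-bearing carbon, and O versus C) and the level and sense of induction are untested on this substrate. If the sense is reversed, the pseudoenantiomeric cinchoninium salt is the first change. Fallback: setting out from 9, unselective C-prenylation with 10 in aqueous KOH gives racemic 2-(but-2-yn-1-yl)-3,5-dihydroxy-4-methyl-4-(3-methylbut-2-en-1-yl)-6-(2-methylpropanoyl)cyclohexa-2,5-dien-1-one F5. This is freed from its regioisomer and resolved by preparative chromatography on a chiral stationary phase, coming back to the route at 11.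

**Step 5.** The copper-mediated crossover may be incomplete, the alkyne may lose out to other fates of the cation, and the enol protonation may give some of the C3 epimer. Fallback: setting out from 11, the closure is run as an all-radical double cyclisation with Mn(OAc)3·2H2O in ethanol and no copper salt (5-exo-trig, then 5-exo-dig, the vinyl radical taking hydrogen from the solvent). This gives (1S,5R,7S)-3-ethylidene-10-hydroxy-4,4,7-trimethyl-9-(2-methylpropanoyl)tricyclo[5.3.1.0^{1,5}]undec-9-ene-8,11-dione F6. A sensitised singlet-oxygen ene reaction gives (1S,5R,7S)-3-(1-hydroperoxyethyl)-10-hydroxy-4,4,7-trimethyl-9-(2-methylpropanoyl)tricyclo[5.3.1.0^{1,5}]undeca-2,9-diene-8,11-dione F7. Kornblum–DeLaMare dehydration with Et3N gives (1S,5R,7S)-3-acetyl-10-hydroxy-4,4,7-trimethyl-9-(2-methylpropanoyl)tricyclo[5.3.1.0^{1,5}]undeca-2,9-diene-8,11-dione F8. Hydrogenation over Pd/C, from the face opposite the bridging ketone, sets C3 and comes back to the route at 13.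

**Step 2.** Acylation of the dianion at a substituted carbanion by an enolisable ester can be low-yielding. Fallback: setting out from 1, the side chain is added last instead of being carried through. Claisen acylation of the lithium enolate of 1 with ethyl acetate gives 2-methylhexane-3,5-dione F1. Its dianion is propionylated with 5 at the terminal methyl carbanion to 2-methylnonane-3,5,7-trione F2. Trianion methoxycarbonylation with 7 gives methyl 2,8-dimethyl-3,5,7-trioxononanoate F3, which Mg(OMe)2 cyclises to 2-methyl-1-(2,4,6-trihydroxy-3-methylphenyl)propan-1-one F4. C-Alkylation of F4 at its one free ring carbon with 1-bromobut-2-yne (aqueous KOH) comes back to the route at 9.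

## Further compounds

F1 | step 2 | 2-methylhexane-3,5-dione | CC(C)C(=O)CC(C)=O
F2 | step 2 | 2-methylnonane-3,5,7-trione | CCC(=O)CC(=O)CC(=O)C(C)C
F3 | step 2 | methyl 2,8-dimethyl-3,5,7-trioxononanoate | COC(=O)C(C)C(=O)CC(=O)CC(=O)C(C)C
F4 | step 2 | 2-methyl-1-(2,4,6-trihydroxy-3-methylphenyl)propan-1-one | Cc1c(O)cc(O)c(C(=O)C(C)C)c1O
F5 | step 4 | racemic 2-(but-2-yn-1-yl)-3,5-dihydroxy-4-methyl-4-(3-methylbut-2-en-1-yl)-6-(2-methylpropanoyl)cyclohexa-2,5-dien-1-one | CC#CCC1=C(O)C(C)(CC=C(C)C)C(O)=C(C(=O)C(C)C)C1=O
F6 | step 5 | (1S,5R,7S)-3-ethylidene-10-hydroxy-4,4,7-trimethyl-9-(2-methylpropanoyl)tricyclo[5.3.1.0^{1,5}]undec-9-ene-8,11-dione | CC=C1C[C@]23C(=O)[C@](C)(C[C@@H]2C1(C)C)C(=O)C(C(=O)C(C)C)=C3O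
F7 | step 5 | (1S,5R,7S)-3-(1-hydroperoxyethyl)-10-hydroxy-4,4,7-trimethyl-9-(2-methylpropanoyl)tricyclo[5.3.1.0^{1,5}]undeca-2,9-diene-8,11-dione | CC(OO)C1=C[C@]23C(=O)[C@](C)(C[C@@H]2C1(C)C)C(=O)C(C(=O)C(C)C)=C3O
F8 | step 5 | (1S,5R,7S)-3-acetyl-10-hydroxy-4,4,7-trimethyl-9-(2-methylpropanoyl)tricyclo[5.3.1.0^{1,5}]undeca-2,9-diene-8,11-dione | CC(=O)C1=C[C@]23C(=O)[C@](C)(C[C@@H]2C1(C)C)C(=O)C(C(=O)C(C)C)=C3O
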